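The free base is the unknown of this flask: the charge is sought at which the electrophile just reaches the wanted part in the given time.

    electrophile + nucleophile → acid set free + target (k1 = 2.8 M⁻¹ h⁻¹)
    nucleophile + acid set free ⇌ protonated nucleophile, settled at all times (K2 = 7500 M⁻¹)
    acid set free + free base ⇌ salt of the base (K3 = 29000 M⁻¹, k3 = 0.61 M⁻¹ h⁻¹)
    acid set free + free base ⇌ idle adduct, settled at all times (K4 = 440 M⁻¹)
    nucleophile + target → over-reaction product (k5 = 0.018 M⁻¹ h⁻¹)
    free base ⇌ dormant form (K6 = 5.8, k6 = 0.024 h⁻¹)

electrophile 0.50 M; nucleophile 0.550 M; time 3.0 d

- the concentration of free base at which the part of the electrophile that has reacted at 3.0 d is just 70 %, in M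

- for acid set free the idle adduct is counted in
- the amount of free base is what is sought; it is there from the start
- run time (flask): 3.0 d

The reckoning below is made by hand, with h for free acid.

1. The mark means x = 0.350 M reacted. That leaves electrophile A = 0.150 M and a nucleophile pool, free plus protonated, of N = 0.200 M.

2. Taking the pool as protonated (its resting state), it holds N of the acid. A surplus S = 0.150 M must then stand free or on base. Salt and over-reaction are left out here.

3. Free nucleophile is N/Λ, where Λ = K·h and K = 7500 M⁻¹. The electrophile is then used at k·A·N/Λ, with k = 2.8 M⁻¹ h⁻¹. If each further acid stays free, h rises by 2 per unit of x, and integration gives Λ = 2√(K·k·A·N·t). In powers of ten this is 0.301 plus 0.5 times 4.66. So the lock Λ, protonated over free nucleophile at the asked time, is 426.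

4. Then h = 0.0568 M. The dormant form is taken as at balance with free base, which is a plain assumption of this reckoning. The adduct's share of the charged base is 78.6 %.

5. The adduct must hold S − h, so the charge is 0.119 M.

6. The weak link is the assumption in step 3: the adduct still takes up 0.351 of acid per unit of added free acid. The lock becomes 366, h becomes 0.0489 M, and the charge 0.133 M.

The forecast says 0.16 M, within 0.13 M to 0.2 M, holding that “the base must hold about 0.13–0.15 M of acid”. That is more than this reckoning gives.

The simulation gives 0.125 M, less than the forecast's low end. The lock is the main brake in this flask: the simulated run without the pairing of nucleophile and acid reaches >99.9 % instead of 70.0 %. With the found charge, the lock reckons to 364 at the asked time, leaving 0.100 % of the charged nucleophile free. The run reads 0.156 % still free at 1.50 d.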